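I counted turnovers. The flask asked about is alder itself, so its readings and the earlier cedar run were what I had to go on.

| setting | alder | cedar | flask |
|---|---|---|---|
| starting material | 0.50 M | 0.50 M | 0.50 M |
| second substrate | 0.25 M | 0.38 M | 0.250 M |
| free catalyst | 4.8 mM | 4.8 mM | 4.8 mM |
| added ligand | 8.2 mM | 8.2 mM | 8.2 mM |
| remark | the very flask that is asked about, followed so far | run made earlier |  |

| run | time / h | target / % | starting material / % |
|---|---|---|---|
| alder | 1.33 | 3.7 | 96.1 |
| alder | 4.00 | 11.5 | 88.0 |
| alder | 6.00 | 16.9 | 82.7 |
| alder | 10.0 | 27.2 | 71.6 |
| alder | 15.0 | 39.3 | 59.9 |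
| alder | 20.0 | 50.8 | 48.9 |
| alder | 25.0 | 60.5 | 39.0 |
| cedar | 2.00 | 5.3 | 94.6 |
| cedar | 3.00 | 7.7 | 91.9 |
| cedar | 4.00 | 10.4 | 89.5 |
| cedar | 6.00 | 15.0 | 84.4 |
| cedar | 10.0 | 24.8 | 74.8 |
| cedar | 15.0 | 35.9 | 63.5 |
| cedar | 25.0 | 55.2 | 44.5 |

(standard deviation of a reading: 0.3 percentage points)

- no earlier run changes the charge of free catalyst; that part of a forecast is a guess

- factor on the rate of making target when 30% of the starting material are converted if free catalyst is charged twice over
- factor on the rate when 30% of the starting material are converted if free catalyst is charged at 0.50 mM instead

Charged at 4.8 mM, each catalyst had to make 31.2 target molecules to reach 30% conversion; I call this turnover number, conversion times c(starting material) over c(free catalyst), the turnover demand.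

I read the alder table down the target column. Between the first two readings each catalyst charged turned over at 3.04 /h, and between the last two at 2.02 /h. Falling c(starting material) and wearing catalyst both stayed open as readings of those figures. By 25.0 h alder had reached 63.0 turnovers. Against that column I set cedar's: with c(second substrate) at 0.38 M, cedar stood lower at the same time, at 55.2% against 60.5%, so second substrate was no help to the target.

With twice the catalyst, the demand fell to 15.6, inside what alder had shown, so I committed to a factor near 2. At 0.50 mM it rose to 300, far past that range, so I put the factor below plain proportion, 0.104.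

The forecast gave 1.8 and 0.11, the second above my limit, saying: “No run varies catalyst, so its order is assumed.”

The simulation gave 2.22 and 0.0254.

    starting material + free catalyst ⇌ catalyst intermediate A (K = 4.50 /M, k = 37.0 /M/h)
    catalyst intermediate A → free catalyst + target (k = 14.0 /h)
    second substrate + free catalyst ⇌ catalyst intermediate B (K = 4.40 /M, k = 410 /M/h)
    catalyst intermediate B → free catalyst + second product (k = 18.0 /h)
    free catalyst + added ligand ⇌ idle complex, settled at all times (K = 140 /M)
    second substrate + catalyst intermediate A → spent catalyst (k = 0.220 /M/h)

Catalyst intermediate A made target at 14 /h and, at c(second substrate) as charged, went to spent catalyst at 0.0550 /h, which is 255 turnovers per loss, more than the flask's demand of 31.2, and at 0.250 d the flask held 5.43% spent catalyst with 17.2% target. At 0.50 mM the demand of 300 lay above those 255 turnovers, and at the same conversion idle complex was 8.99% of the catalyst and spent catalyst 75.9%.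

The numbers in the tables were computed with constants of no real substance; scatter was added.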